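Remark (assumption on the chemistry): the sense of induction in step 2 is taken from the usual C–H···O binding model of the oxazaborolidinium catalyst, which here points to the catalyst built from (R)-α,α-diphenylprolinol; should the first run show the opposite sense, the enantiomeric catalyst is used and nothing else changes.

## Structural features

The target 34 is a C30 terpenoid acetate made of two trans-fused oxepane–cyclohexane bicycles (rings A/B and C/D) joined by the two-carbon bridge C13–C14 between ring carbons C12 and C15. Locants are those of the SMILES backbone, C1 (exocyclic CH2) to C25 (acetoxy carbon), with O6 and O21 counted. In each bicycle a quaternary fusion carbon with an axial methyl (C11, C16) lies between an oxygen-bearing fusion CH (C5, C22; H anti to the methyl) and the CH that carries the bridge (C12, C15; bridge equatorial, cis to the methyl), and the ring oxygen is bonded to a gem-dimethyl carbon (C7, C20). Matching C2/C25, C5/C22, C11/C16 and C12/C15 shows that both bicycles have the same absolute configuration, so the molecule is pseudo-C2-symmetric. The halves differ only at four sites: C2 is an exocyclic methylene and C8 an (S)-carbinol, whereas C25 is a tertiary acetate (oxygen axial, syn to the C16 methyl) and C19 a ketone. The fragile groups are the 1,1-disubstituted alkene (acid-induced migration, attack by radicals), the hindered tertiary acetate (ionisation, elimination) and the enolisable α-alkoxy ketone. The real difficulty lies in the two quaternary stereocentres flanked by further stereocentres, in closing seven-membered ethers onto a fully substituted carbon, and in making the C13–C14 bond between two CH2 groups that hang on very congested ring carbons. The key step exploits ring A (C2–C5, C11, C12): its 1,4-dioxygenation (C5–O and sp2 C2) with vicinal quaternary C11 and C12 is the pattern of a methylbenzoquinone whose methyl-bearing alkene acts as dienophile. Because ring C shows the same pattern, one cycloadduct can serve both halves.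

## Logic of the disconnections

34 from 32. The C1=C2 π bond is traced back to a C2–O/C1–Si pair and the C8 hydroxyl to its silyl ether. The methylene is kept masked because an sp2 C2 next to a C13 radical invites a 1,2-vinyl shift; the gain is that alkene and free carbinol appear only in the last step. The demand is an acid-mediated elimination mild enough for the tertiary acetate.

32 from 23 and 30. The C13–C14 bond, the centre of the bridge, is cut, which divides the molecule into two bicycles of identical configuration, each keeping one CH2. The demand is a cross-coupling of two β-branched primary carbons that is selective for the hetero-product; this is met by turning only 30 into a nucleophile (31) and letting 23 enter as a radical.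

30 from 29, 28 and 25, and 25 from 19. The cuts are the acetyl C–O bond, the C19 carbonyl (back to a carbinol), the C14–I bond (back to C14–CO2H with loss of the carboxyl carbon) and the C25–CH3 bond. The order is forced: a free hydroxyl γ to the carboxyl would lactonise and a ketone β to the iodide would eliminate, so the methyl group is added at the carboxylate stage, the alkoxide is capped in the flask, and only then is the carboxyl exchanged for iodine.

23 from 21, and 21 from 19. The cuts are the C13–I bond (again from the acid) and the C2–C1 bond (a silylmethyl nucleophile on the C2 ketone). The same ordering rules apply; the gain is that both halves leave the same compound 19 by two-step and four-step branches.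

19 from 17. The O6–C7 bond of ring B is cut, returning to an open-chain epoxy alcohol. The demand is opening of the epoxide at its tertiary carbon (seven-membered mode) by the C5 hydroxyl, with C8 untouched so that its configuration is that of the epoxide.

17 from 16. The epoxide C–O bonds are cut back to a trisubstituted alkene. The alkene is far from the ring stereocentres, so the reagent must impose the C8 configuration.

16 from 15, and 15 from 13. The C7=C8 bond and then the C8–C9 bond are cut, each back to a lactol carbon. The C5 hydroxyl thus needs no protecting group: it is tied up as a lactol before each olefination and freed by it.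

13 from 12, and 12 from 9. The C14 carboxyl goes back to the free aldehyde, and the two aldehyde carbons C9 and C14 are reconnected as the C9=C14 alkene of a temporary cyclohexene. The demand is that the two arms be told apart, which the C5 hydroxyl does by capturing C9 as a five-membered lactol.

9 from 8, 8 from 7, and 7 from 5. The C5–H bond (hydride), the ketal at C2 and the lost C4–OMe bond are restored. The demand is to distinguish the two ring A carbonyls and to deliver hydride anti to the C11 methyl while the bicycle is still rigid.

5 from 2 and 3. The C10–C11 and C12–C13 bonds are cut in a retro-[4+2] sense. This removes ring A's quaternary centre, its neighbour C12 and both arms at once, leaving a flat quinone and a C4 diene. The demand is addition at the methyl-bearing alkene only, on one face, followed by inversion at C12.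

2 from 1. The two carbonyl oxygens go back to a phenol with a free para position.

## Other disconnections considered

Alternative 1: The cut is through C14–C15 and C16–C17, so ring C starts as enone A2 and the west half as aldehyde A3. Forward, copper-catalysed conjugate addition of Grignard reagent A4 to A2 and aldol addition to A3 in the same flask give A1. In its favour: the union is polar, hetero-selective by construction and sets the C16 quaternary centre anti to the C22 silyloxy group in the same operation; the regiodefined C15 enolate is otherwise hard to reach. Against it here: the C14 carbinol must be removed afterwards, A2 needs its own enantioselective synthesis, and ring D must then be closed late on the whole molecule next to the C2 methylene. A hindered enolate beside a new quaternary centre adding to an enolisable aldehyde is also prone to reversal. Comparison: as a union step Alternative 1 is the better founded, since the chosen plan relies on a nickel-mediated coupling of two congested alkyl partners. The chosen plan is ahead in step economy and in structure, because one intermediate (19) supplies both bicycles and ring D costs no extra steps. A3 itself could be made by the chosen key step.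

Alternative 2: The cut is the O6–C7 bond, but reached from a six-membered ether: tetrahydropyran A6 (O6 bonded to C8, tertiary hydroxyl on C7) is expanded to oxepane acetate A5. Forward, activation of the tertiary hydroxyl lets O6 bridge to C7 and acetate opens the bridged oxonium ion at C8. In its favour: it uses the six-membered epoxide opening, which is the normally preferred mode, and it is stereospecific (two inversions at C8). Against it: a tertiary triflate can simply eliminate, acetate may add at the tertiary carbon and return a tetrahydropyran, and it costs two to three operations where the chosen plan uses one. It also says nothing about ring A or the bridge. Comparison: on regiochemical reliability of the ring closure Alternative 2 is the better and on stereochemical fidelity it is the equal; on step count the chosen plan is shorter. The same idea is therefore held as the recourse for step 11.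

Alternative 3: The cut is the C2–C12 bond; enyne A8, with ring B already in place, is cycloisomerised to diene A7. Forward, a palladium hydride (divalent palladium, formed from zerovalent palladium and AcOH) adds to the alkyne, the vinylpalladium inserts the C12=C13 alkene and β-hydride loss from C14 gives the enol ether. In its favour: it is atom-economic, installs the C2 methylene directly and leaves C14 as a masked aldehyde. Against it: C12 is created in an insertion next to the quaternary C11 with only the existing ring to direct it. The quaternary centre and the oxepane must be built first by other means. The chemistry also cannot serve ring C, where C25 carries a methyl and an acetate, so the pseudo-symmetry goes unused. Comparison: for the methylene Alternative 3 is the better, because the chosen plan has to carry C2 masked through the radical steps. For C11/C12 the chosen cycloaddition is the more secure, since it sets the quaternary centre in the first C–C step and fixes C12 by equilibration. Overall the chosen plan is shorter because its early intermediates are shared by both halves.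

Key step: step 2

## Route

Step 1
Reactants: 1 2-methoxy-6-methylphenol
Product: 2 2-methoxy-6-methyl-1,4-benzoquinone
Conditions: ON(SO3K)2 (2.2 equiv), KH2PO4, H2O/acetone, 0 °C → rt
Reagents that add atoms: potassium nitrosodisulfonate, [K+].[K+].[O]N(S(=O)(=O)[O-])S(=O)(=O)[O-]
Why: Teuber oxidation: the nitroxyl radical oxidises the phenol to its phenoxyl radical and a second equivalent adds at the free para position and collapses to the p-quinone; both ortho positions are blocked.

Step 2
Reactants: 2 2-methoxy-6-methyl-1,4-benzoquinone; 3 buta-1,3-diene
Product: 5 trans-fused (4aS,8aS)-3-methoxy-4a-methyl-4a,5,8,8a-tetrahydronaphthalene-1,4-dione, via cis cycloadduct 4 (not isolated)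
Conditions: (R)-3,3-diphenyl-1-(2-methylphenyl)tetrahydro-1H,3H-pyrrolo[1,2-c][1,3,2]oxazaborole·HNTf2 (20 mol%), 3 (excess), CH2Cl2, −78 → −40 °C; then Et3N, −40 °C → rt
Reagents that add atoms: none
Why: The cationic boron binds the more basic vinylogous-ester carbonyl (the later C2) on the side of the neighbouring C–H and so activates only the methyl-bearing alkene, while the methoxy-bearing alkene is a deactivated push–pull system. Butadiene then adds in a concerted, asynchronous [4+2] cycloaddition (closest known type: oxazaborolidinium-catalysed Diels–Alder reactions of unsymmetrical quinones), forming C10–C11 and C12–C13 and closing the temporary six-membered carbocycle in one intermolecular suprafacial event that gives 4. C11 is set by the catalyst, whose aryl group screens one face of the bound alkene so that the diene arrives from the other. C12 is first cis by suprafaciality and is then set under thermodynamic control: Et3N, which also stops catalysis, enolises the C2 carbonyl toward C12 and reprotonation gives the trans-fused 5, in which C13 is cis to the C11 methyl. The selectivities needed are site selectivity between the two quinone alkenes (methoxy group and binding site), facial selectivity (catalyst) and trans fusion (equilibration, helped by crystallisation); regiochemistry does not arise with a symmetrical diene.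

Step 3
Reactants: 5 trans-fused methoxy ene-dione
Product: 7 trans-fused (4aS,8aS)-4a-methyl-2,3,4a,5,8,8a-hexahydronaphthalene-1,4-dione, via methoxy dione 6 (not isolated)
Conditions: SmI2 (4.5 equiv), THF/MeOH, −78 °C
Reagents that add atoms: none
Why: SmI2 reduces the ene-dione C3=C4 bond and then cleaves the C4–OMe bond of the resulting α-methoxy ketone at C5 (known single-electron reduction of ene-diones and of α-heterosubstituted ketones). At −78 °C the samarium enolates are protonated at C3 and C4 only, so C12 is not epimerised.

Step 4
Reactants: 7 trans-fused dione
Product: 8 C2 ethylene ketal of 7 (dioxolane at the carbonyl next to the fusion CH; C5 ketone free)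
Conditions: Me3SiOCH2CH2OSiMe3 (1.1 equiv), Me3SiOTf (5 mol%), CH2Cl2, −78 → −20 °C
Reagents that add atoms: 1,2-bis(trimethylsilyloxy)ethane, C[Si](C)(C)OCCO[Si](C)(C)C
Why: Silyl triflate-catalysed ketalisation under kinetic control takes the C2 carbonyl, flanked by CH2 and CH, and leaves the C5 carbonyl, which is shielded by the quaternary C11; the low temperature avoids enol ether formation toward C12.

Step 5
Reactants: 8 keto ketal
Product: 9 C5 alcohol (hydroxyl equatorial and cis to the C11 methyl; trans fusion; C2 dioxolane)
Conditions: NaBH4, MeOH, 0 °C
Reagents that add atoms: none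
Why: Hydride adds axially from the face opposite the axial C11 methyl, as in reductions of angularly methylated trans-decalones, and gives the equatorial alcohol with the C5 configuration of the target; no other carbonyl is free.

Step 6
Reactants: 9 C5 alcohol
Product: 12 lactol aldehyde (five-membered C5–O–C9 lactol trans-fused to ring A; CH2CHO on C12), via ozonide 10 (not isolated), via hydroxy dialdehyde 11 (not isolated)
Conditions: O3, CH2Cl2, −78 °C; then PPh3, −78 °C → rt
Reagents that add atoms: ozone, [O-][O+]=O
Why: Ozonolysis of the only alkene with reductive work-up; the equatorial C5 hydroxyl closes a five-membered lactol on the C9 aldehyde, whereas a lactol on C14 would need a bridged ring with three axial substituents, so C14 stays a free aldehyde.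

Step 7
Reactants: 12 lactol aldehyde
Product: 13 lactol acid (CH2CO2H on C12)
Conditions: NaClO2, NaH2PO4, 2-methylbut-2-ene, t-BuOH/H2O, 0 °C
Reagents that add atoms: sodium chlorite, [Na+].[O-]Cl=O
Why: Pinnick oxidation: the free aldehyde adds chlorite directly, while the lactol can react only through its minor open form; the alkene scavenger removes HOCl, which would otherwise oxidise the lactol.

Step 8
Reactants: 13 lactol acid
Product: 15 six-membered lactol acid (C5–O–C8 lactol; chain C10–C9–C8), via enol ether 14 (not isolated)
Conditions: Ph3P(CH2OMe)Cl, KN(SiMe3)2 (excess), THF, 0 °C → rt; then 0.5 M HCl, THF, 0 °C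
Reagents that add atoms: (methoxymethyl)triphenylphosphonium chloride, COC[P+](c1ccccc1)(c1ccccc1)c1ccccc1.[Cl-]; water, O
Why: Wittig reaction on the lactol through its open aldehyde form (the carboxylate is inert to the ylide), then hydrolysis of the enol ether to the C8 aldehyde, which closes on the freed C5 hydroxyl. Enol ethers hydrolyse much faster than the dioxolane.

Step 9
Reactants: 15 six-membered lactol acid
Product: 16 alkene hydroxy acid (4-methylpent-3-enyl chain on C11; free C5–OH)
Conditions: i-PrPPh3I, n-BuLi (excess), THF, 0 °C → rt
Reagents that add atoms: isopropyltriphenylphosphonium iodide, CC(C)[P+](c1ccccc1)(c1ccccc1)c1ccccc1.[I-]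
Why: A second lactol Wittig reaction with the isopropylidene ylide forms the C7=C8 alkene and releases the C5 hydroxyl in the same step; no alkene geometry is at stake.

Step 10
Reactants: 16 alkene hydroxy acid
Product: 17 (8S)-epoxide (C7–C8 oxirane)
Conditions: 1,2:4,5-di-O-isopropylidene-β-L-erythro-2,3-hexodiulo-2,6-pyranose (30 mol%), KHSO5 (as 2KHSO5·KHSO4·K2SO4), K2CO3, Bu4NHSO4, MeCN/CH2(OMe)2/aq. Na2B4O7, 0 °C
Reagents that add atoms: potassium peroxymonosulfate, [K+].[O-]S(=O)(=O)OO
Why: Shi epoxidation: the chiral dioxirane transfers oxygen through a spiro transition state. The ketone of the L-fructose series should give the (S) configuration at the CH carbon of a 2-methylalk-2-ene, and the alkene is too far from the ring stereocentres for the substrate to interfere.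

Step 11
Reactants: 17 (8S)-epoxide
Product: 19 keto hydroxy acid (trans-fused oxepane with 8S hydroxyl; C2 ketone; CH2CO2H on C12), via oxepane ketal 18 (not isolated)
Conditions: (CF3)2CHOH, 0 °C → rt; then 1 M HCl, THF, rt
Reagents that add atoms: water, O
Why: In the ionising, hydrogen-bond-donating solvent the epoxide opens with positive charge at the tertiary C7, which the C5 hydroxyl captures in the seven-membered mode (known endo-selective epoxide-opening cyclisation of trisubstituted epoxides). C8 keeps its C–O bond and configuration, and the two equatorial tethers give the trans fusion. Aqueous acid then removes the dioxolane.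

Step 12
Reactants: 19 keto hydroxy acid
Product: 21 west acid (C2 bears OSiEt3 and CH2SiMe3; C8 OSiEt3; CH2CO2H on C12), via tris-silyl compound 20 (not isolated)
Conditions: Me3SiCH2MgCl (5 equiv), CeCl3, THF, −78 → 0 °C; then Et3SiOTf, −78 → 0 °C; aq. NaHCO3
Reagents that add atoms: (trimethylsilyl)methylmagnesium chloride, C[Si](C)(C)C[Mg]Cl; triethylsilyl trifluoromethanesulfonate, CC[Si](CC)(CC)OS(=O)(=O)C(F)(F)F
Why: CeCl3-promoted Grignard addition to the hindered, enolisable C2 ketone (first half of a Peterson olefination); the carboxylate is inert and cannot lactonise while anionic, and the silyl triflate caps the tertiary alkoxide before a free γ-hydroxy acid can form. The C2 configuration (equatorial attack expected) does not matter because the centre is destroyed in step 19.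

Step 13
Reactants: 21 west acid
Product: 23 west iodide (CH2I on C12; C2 and C8 as in 21), via thiohydroxamate ester 22 (not isolated)
Conditions: N-hydroxypyridine-2-thione, N,N′-dicyclohexylcarbodiimide, 4-(dimethylamino)pyridine (cat.), CH2Cl2, 0 °C, dark; then CHI3, benzene, hν, 60 °C
Reagents that add atoms: iodoform, IC(I)I
Why: Barton decarboxylative iodination: the ester fragments under light to the C13 radical, which takes iodine from CHI3 and carries the chain. With C2 sp3 there is no alkene or carbonyl next to the radical for a 1,2-shift, and the product is not a β-halo ketone and so cannot eliminate.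

Step 14
Reactants: 19 keto hydroxy acid
Product: 25 east acid (C25 methyl equatorial and OSiEt3 axial; C19 OSiEt3; CH2CO2H on C15), via tris-silyl compound 24 (not isolated)
Conditions: MeMgBr (5 equiv), CeCl3, THF, −78 → 0 °C; then Et3SiOTf, −78 → 0 °C; aq. NaHCO3
Reagents that add atoms: methylmagnesium bromide, C[Mg]Br; triethylsilyl trifluoromethanesulfonate, CC[Si](CC)(CC)OS(=O)(=O)C(F)(F)F
Why: The axial approach to the carbonyl is blocked by the syn-axial C16 methyl, so the methyl group enters equatorially and the oxygen ends axial, syn to that methyl, as in the target. Capping in the flask prevents lactonisation, as in step 12.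

Step 15
Reactants: 25 east acid
Product: 28 east diol iodide (CH2I on C15; C25 tertiary alcohol; C19 secondary alcohol), via thiohydroxamate ester 26 (not isolated), via bis-silyl iodide 27 (not isolated)
Conditions: N-hydroxypyridine-2-thione, N,N′-dicyclohexylcarbodiimide, 4-(dimethylamino)pyridine (cat.), CH2Cl2, 0 °C, dark; then CHI3, benzene, hν, 60 °C; then HF·pyridine, THF, 0 °C → rt
Reagents that add atoms: iodoform, IC(I)I
Why: Barton decarboxylative iodination as in step 13, followed by fluoride cleavage of both triethylsilyl ethers; once the carboxyl group is gone the free tertiary alcohol has nothing to lactonise with.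

Step 16
Reactants: 28 east diol iodide
Product: 29 east keto alcohol iodide (C19 ketone; C25 tertiary alcohol)
Conditions: Dess–Martin periodinane, NaHCO3, CH2Cl2, rt
Reagents that add atoms: none
Why: Dess–Martin oxidation converts the only secondary alcohol into the C19 ketone; the tertiary alcohol and the alkyl iodide are inert under the buffered conditions.

Step 17
Reactants: 29 east keto alcohol iodide
Product: 30 east acetate iodide (C25 tertiary acetate; C19 ketone; CH2I on C15)
Conditions: Ac2O, Sc(OTf)3 (5 mol%), MeCN, −20 °C
Reagents that add atoms: acetic anhydride, CC(=O)OC(C)=O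
Why: Lewis acid-catalysed acylation is the known answer for hindered tertiary alcohols, and the low temperature limits ionisation and elimination; no carboxylic acid is present, so no lactone can form.

Step 18
Reactants: 30 east acetate iodide; 23 west iodide
Product: 32 coupled bis-bicycle (C13–C14 bond formed; west C2 and C8 still silylated), via alkylzinc iodide 31 (not isolated)
Conditions: 30 (1.8 equiv), Zn dust, LiCl, THF, 40 °C; then 23, Ni(cod)2 (10 mol%), 2,2′:6′,2″-terpyridine (10 mol%), THF/DMA, rt
Reagents that add atoms: none
Why: LiCl-assisted zinc insertion tolerates the ketone and the acetate; the nickel-catalysed alkyl–alkyl Negishi coupling of unactivated primary iodides then proceeds by iodine abstraction from 23 by an alkyl complex of monovalent nickel, capture of the C13 radical at nickel and reductive elimination. A radical pathway is little affected by β-branching, and cross-selectivity follows from only 30 having been made nucleophilic.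

Step 19
Reactants: 32 coupled bis-bicycle
Product: 34 target, via hydroxysilane 33 (not isolated)
Conditions: 48% aq. HF, MeCN, 0 °C → rt
Reagents that add atoms: none
Why: HF cleaves both triethylsilyl ethers and the liberated tertiary β-hydroxysilane undergoes the acid-mediated Peterson elimination, which can place the alkene only between C1 and C2. Acetate, ketone and ring ethers should survive dilute HF.

## Compound list

1 | 2-methoxy-6-methylphenol | COc1cccc(C)c1O | starting material
2 | 2-methoxy-6-methyl-1,4-benzoquinone | COC1=CC(=O)C=C(C)C1=O | intermediate
3 | buta-1,3-diene | C=CC=C | starting material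
4 | cis-fused (4aS,8aR)-3-methoxy-4a-methyl-4a,5,8,8a-tetrahydronaphthalene-1,4-dione | O=C1C=C(OC)C(=O)[C@@]2(C)CC=CC[C@@H]12 | intermediate (not isolated)
5 | trans-fused (4aS,8aS)-3-methoxy-4a-methyl-4a,5,8,8a-tetrahydronaphthalene-1,4-dione | O=C1C=C(OC)C(=O)[C@@]2(C)CC=CC[C@H]12 | intermediate
6 | trans-fused 3-methoxy-4a-methyl-2,3,4a,5,8,8a-hexahydronaphthalene-1,4-dione (both C3 epimers) | O=C1CC(OC)C(=O)[C@@]2(C)CC=CC[C@H]12 | intermediate (not isolated)
7 | trans-fused (4aS,8aS)-4a-methyl-2,3,4a,5,8,8a-hexahydronaphthalene-1,4-dione | O=C1CCC(=O)[C@@]2(C)CC=CC[C@H]12 | intermediate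
8 | mono(ethylene ketal) of 7 at C2 (carbonyl next to the fusion CH); C5 ketone free; trans fusion | O1CCOC12CCC(=O)[C@@]3(C)CC=CC[C@H]23 | intermediate
9 | C5 alcohol of 8; hydroxyl equatorial, cis to the C11 methyl; trans fusion | O1CCOC12CC[C@H](O)[C@@]3(C)CC=CC[C@H]23 | intermediate
10 | ozonide of 9 (1,2,4-trioxolane across C9 and C14) | O1CCOC12CC[C@H](O)[C@@]3(C)CC4OOC(O4)C[C@H]23 | intermediate (not isolated)
11 | open hydroxy dialdehyde: ring A with C2 dioxolane, C5–OH, CH2CHO on C11 and on C12 | O1CCOC12CC[C@H](O)[C@@](C)(CC=O)[C@@H]2CC=O | intermediate (not isolated)
12 | lactol aldehyde: five-membered C5–O–C9(OH) lactol (both anomers) trans-fused to ring A; CH2CHO on C12 cis to the C11 methyl | O1CCOC12CC[C@@H]3OC(O)C[C@@]3(C)[C@@H]2CC=O | intermediate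
13 | lactol acid: as 12 with CH2CO2H on C12 | O1CCOC12CC[C@@H]3OC(O)C[C@@]3(C)[C@@H]2CC(=O)O | intermediate
14 | enol ether: ring A with C5–OH, 3-methoxyprop-2-enyl on C11, CH2CO2H on C12 | O1CCOC12CC[C@H](O)[C@@](C)(CC=COC)[C@@H]2CC(=O)O | intermediate (not isolated)
15 | six-membered lactol acid: C5–O–C8(OH) lactol (both anomers) trans-fused to ring A; CH2CO2H on C12 | O1CCOC12CC[C@@H]3OC(O)CC[C@@]3(C)[C@@H]2CC(=O)O | intermediate
16 | alkene hydroxy acid: ring A with C2 dioxolane, C5–OH, 4-methylpent-3-enyl on C11, CH2CO2H on C12 | O1CCOC12CC[C@H](O)[C@@](C)(CCC=C(C)C)[C@@H]2CC(=O)O | intermediate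
17 | (8S)-epoxide of 16 (3,3-dimethyloxirane at C7–C8) | O1CCOC12CC[C@H](O)[C@@](C)(CC[C@@H]3OC3(C)C)[C@@H]2CC(=O)O | intermediate
18 | oxepane ketal acid: rings A/B closed (O6–C7), 8S hydroxyl, C2 dioxolane, CH2CO2H on C12 | O1CCOC12CC[C@@H]3OC(C)(C)[C@@H](O)CC[C@@]3(C)[C@@H]2CC(=O)O | intermediate (not isolated)
19 | keto hydroxy acid: trans-fused oxepane–cyclohexanone, C2 (or C25) ketone, 8S (or C19) hydroxyl, CH2CO2H on C12 (or C15); ring centres as in 34 | O=C1CC[C@@H]2OC(C)(C)[C@@H](O)CC[C@@]2(C)[C@@H]1CC(=O)O | intermediate
20 | triethylsilyl ester of 21 | CC[Si](CC)(CC)O[C@]1(C[Si](C)(C)C)CC[C@@H]2OC(C)(C)[C@@H](O[Si](CC)(CC)CC)CC[C@@]2(C)[C@@H]1CC(=O)O[Si](CC)(CC)CC | intermediate (not isolated)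
21 | west acid: C2 with axial OSiEt3 (syn to the C11 methyl) and CH2SiMe3; C8 OSiEt3; CH2CO2H on C12 | CC[Si](CC)(CC)O[C@]1(C[Si](C)(C)C)CC[C@@H]2OC(C)(C)[C@@H](O[Si](CC)(CC)CC)CC[C@@]2(C)[C@@H]1CC(=O)O | intermediate
22 | 2-thioxopyridin-1-yl ester of 21 | CC[Si](CC)(CC)O[C@]1(C[Si](C)(C)C)CC[C@@H]2OC(C)(C)[C@@H](O[Si](CC)(CC)CC)CC[C@@]2(C)[C@@H]1CC(=O)On1ccccc1=S | intermediate (not isolated)
23 | west iodide: as 21 with CH2I on C12 | CC[Si](CC)(CC)O[C@]1(C[Si](C)(C)C)CC[C@@H]2OC(C)(C)[C@@H](O[Si](CC)(CC)CC)CC[C@@]2(C)[C@@H]1CI | intermediate
24 | triethylsilyl ester of 25 | CC[Si](CC)(CC)OC(=O)C[C@H]1[C@]2(C)CC[C@H](O[Si](CC)(CC)CC)C(C)(C)O[C@H]2CC[C@@]1(C)O[Si](CC)(CC)CC | intermediate (not isolated)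
25 | east acid: C25 with equatorial methyl and axial OSiEt3 (syn to the C16 methyl); C19 OSiEt3; CH2CO2H on C15 | OC(=O)C[C@H]1[C@]2(C)CC[C@H](O[Si](CC)(CC)CC)C(C)(C)O[C@H]2CC[C@@]1(C)O[Si](CC)(CC)CC | intermediate
26 | 2-thioxopyridin-1-yl ester of 25 | S=c1ccccn1OC(=O)C[C@H]1[C@]2(C)CC[C@H](O[Si](CC)(CC)CC)C(C)(C)O[C@H]2CC[C@@]1(C)O[Si](CC)(CC)CC | intermediate (not isolated)
27 | east bis(triethylsilyl) iodide: as 25 with CH2I on C15 | IC[C@H]1[C@]2(C)CC[C@H](O[Si](CC)(CC)CC)C(C)(C)O[C@H]2CC[C@@]1(C)O[Si](CC)(CC)CC | intermediate (not isolated)
28 | east diol iodide: C25 tertiary alcohol (OH axial), C19 secondary alcohol, CH2I on C15 | IC[C@H]1[C@]2(C)CC[C@H](O)C(C)(C)O[C@H]2CC[C@@]1(C)O | intermediate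
29 | east keto alcohol iodide: C19 ketone, C25 tertiary alcohol, CH2I on C15 | IC[C@H]1[C@]2(C)CCC(=O)C(C)(C)O[C@H]2CC[C@@]1(C)O | intermediate
30 | east acetate iodide: C19 ketone, (25R) tertiary acetate, CH2I on C15 | IC[C@H]1[C@]2(C)CCC(=O)C(C)(C)O[C@H]2CC[C@@]1(C)OC(C)=O | intermediate
31 | alkylzinc iodide from 30 (C14–ZnI) | I[Zn]C[C@H]1[C@]2(C)CCC(=O)C(C)(C)O[C@H]2CC[C@@]1(C)OC(C)=O | intermediate (not isolated)
32 | coupled bis-bicycle: full skeleton of 34 with C2 carrying OSiEt3 and CH2SiMe3 and C8 carrying OSiEt3 | CC[Si](CC)(CC)O[C@]1(C[Si](C)(C)C)CC[C@@H]2OC(C)(C)[C@@H](O[Si](CC)(CC)CC)CC[C@@]2(C)[C@@H]1CC[C@H]1[C@]2(C)CCC(=O)C(C)(C)O[C@H]2CC[C@@]1(C)OC(C)=O | intermediate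
33 | desilylated hydroxysilane: as 32 with free C8–OH and C2(OH)CH2SiMe3 | O[C@]1(C[Si](C)(C)C)CC[C@@H]2OC(C)(C)[C@@H](O)CC[C@@]2(C)[C@@H]1CC[C@H]1[C@]2(C)CCC(=O)C(C)(C)O[C@H]2CC[C@@]1(C)OC(C)=O | intermediate (not isolated)
34 | target, CNP0148623.1: (5S,8S,11S,12R,15S,16S,22S,25R) in backbone locants | C=C1CC[C@@H]2OC(C)(C)[C@@H](O)CC[C@@]2(C)[C@@H]1CC[C@H]1[C@]2(C)CCC(=O)C(C)(C)O[C@H]2CC[C@@]1(C)OC(C)=O | target

## Step count and least certain steps

Total: 19 steps. Longest linear sequence: 17 steps (steps 1–11, 14–17, 18, 19); the west branch (steps 12, 13) adds two steps from 19.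

Step 2 (key step). Most likely failure: loss of facial control. Butadiene is a weak diene, so the reaction must run warmer than with activated dienes and an uncatalysed or proton-catalysed background addition can compete; the assumed sense of induction may also be wrong. Slow enolisation next to the vinylogous-ester carbonyl during the epimerisation is a lesser concern. Fallback: the route is made independent of the catalyst for enantiopurity by a classical separation at alcohol 9. Scalemic 9 would be esterified with (S)-2-methoxy-2-phenylacetic acid (N,N′-diisopropylcarbodiimide, 4-(dimethylamino)pyridine cat., CH2Cl2). The (S)-2-methoxy-2-phenylacetate of 9, F1, would be separated by crystallisation or chromatography from the diastereomeric ester of the enantiomer of 9, F2. F1 would then be cleaved with K2CO3 in MeOH, which returns enantiopure 9 to the route.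

Step 7. Most likely failure: over-oxidation. The lactol is in equilibrium with its hydroxy aldehyde and may be oxidised as well, giving a mixture. Fallback: oxidise both carbons on purpose and come back by reduction. 12 would be treated with 2,2,6,6-tetramethylpiperidin-1-oxyl (cat.) and PhI(OAc)2 in MeCN/H2O to give the lactone acid F3 (C9 lactone, C14 acid). i-Bu2AlH (2.2 equiv, CH2Cl2, −78 °C) would then reduce the lactone of the aluminium carboxylate to the lactol and rejoin the route at 13.

Step 11. Most likely failure: attack of the C5 hydroxyl at the secondary C8 (six-membered mode) in place of the tertiary C7, because the smaller ring forms faster unless the C7–O bond is well ionised. Rearrangement of the epoxide to a ketone is a second diversion. Fallback: use the six-membered mode deliberately and move the oxygen afterwards. Treatment of 17 with KOt-Bu (t-BuOH/THF) should give the tetrahydropyran tertiary alcohol F4 by SN2 attack at C8 with inversion. Solvolysis of F4 in buffered acetic acid (Zn(OAc)2, AcOH/H2O, heat) should ionise the tertiary hydroxyl, let O6 bridge to C7 and allow acetate to open the oxonium ion at C8 with a second inversion. An acetate that adds at C7 can re-ionise, whereas the secondary acetate cannot, and the dioxolane is lost under these conditions; this gives the oxepane acetate keto acid F5. Methanolysis (K2CO3, MeOH) then gives 19.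

Step 18. Most likely failure: reduction and β-hydride elimination of the alkylnickel intermediates, or homocoupling, because both carbons are β-branched next to quaternary centres and the productive coupling is slow. Fallback: change the radical precursor and the catalyst system and skip the iodide on the west side. Acid 21 would be converted into its N-acyloxyphthalimide F6 (N-hydroxyphthalimide, N,N′-diisopropylcarbodiimide). F6 would be coupled with alkylzinc iodide 31 (from 30) in a decarboxylative Negishi reaction (NiCl2·glyme, 4,4′-di-tert-butyl-2,2′-bipyridine, THF/DMF, rt), in which the C13 radical arises by electron transfer to the ester and loss of CO2. The product is 32, where the route is rejoined.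

## Further compounds

F1 | step 2 | (S)-2-methoxy-2-phenylacetate of 9 | O1CCOC12CC[C@H](OC(=O)[C@@H](OC)c4ccccc4)[C@@]3(C)CC=CC[C@H]23
F2 | step 2 | (S)-2-methoxy-2-phenylacetate of the enantiomer of 9 | O1CCOC12CC[C@@H](OC(=O)[C@@H](OC)c4ccccc4)[C@]3(C)CC=CC[C@@H]23
F3 | step 7 | lactone acid: C5–O–C9(=O) γ-lactone trans-fused to ring A, C2 dioxolane, CH2CO2H on C12 | O1CCOC12CC[C@@H]3OC(=O)C[C@@]3(C)[C@@H]2CC(=O)O
F4 | step 11 | tetrahydropyran alcohol: O6 bonded to C8 (8R), 2-hydroxypropan-2-yl on C8, C2 dioxolane, CH2CO2H on C12 | O1CCOC12CC[C@@H]3O[C@@H](C(C)(C)O)CC[C@@]3(C)[C@@H]2CC(=O)O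
F5 | step 11 | C8 acetate of 19 | O=C1CC[C@@H]2OC(C)(C)[C@@H](OC(C)=O)CC[C@@]2(C)[C@@H]1CC(=O)O
F6 | step 18 | N-acyloxyphthalimide of 21 | CC[Si](CC)(CC)O[C@]1(C[Si](C)(C)C)CC[C@@H]2OC(C)(C)[C@@H](O[Si](CC)(CC)CC)CC[C@@]2(C)[C@@H]1CC(=O)ON1C(=O)c2ccccc2C1=O
A1 | alternative 1 | aldol adduct of the three-component union | C=C1CC[C@@H]2OC(C)(C)[C@@H](O[Si](C)(C)C(C)(C)C)CC[C@@]2(C)[C@@H]1C[C@@H](O)[C@H]1[C@](C)(CCC=C(C)C)[C@@H](O[Si](CC)(CC)CC)CCC1=O
A2 | alternative 1 | 3-methyl-4-(triethylsilyloxy)cyclohex-2-enone with the C22 configuration of 34 | O=C1C=C(C)[C@@H](O[Si](CC)(CC)CC)CC1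
A3 | alternative 1 | ring A/B aldehyde (C2 methylene, C8 tert-butyldimethylsilyl ether, CH2CHO on C12) | C=C1CC[C@@H]2OC(C)(C)[C@@H](O[Si](C)(C)C(C)(C)C)CC[C@@]2(C)[C@@H]1CC=O
A4 | alternative 1 | 4-methylpent-3-enylmagnesium bromide | CC(C)=CCC[Mg]Br
A5 | alternative 2 | ring A/B ketone with C8 acetate and tert-butyl ester | O=C1CC[C@@H]2OC(C)(C)[C@@H](OC(C)=O)CC[C@@]2(C)[C@@H]1CC(=O)OC(C)(C)C
A6 | alternative 2 | tetrahydropyran precursor with 2-hydroxypropan-2-yl on C8 | O=C1CC[C@@H]2O[C@@H](C(C)(C)O)CC[C@@]2(C)[C@@H]1CC(=O)OC(C)(C)C
A7 | alternative 3 | ring A/B diene with C2 methylene and C13=C14 silyl enol ether | C=C1CC[C@@H]2OC(C)(C)[C@@H](O[Si](C)(C)C(C)(C)C)CC[C@@]2(C)[C@@H]1/C=C/O[Si](C)(C)C(C)(C)C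
A8 | alternative 3 | oxepane enyne (but-3-ynyl on C5; 3-silyloxyprop-1-enyl on C11) | C#CCC[C@@H]1OC(C)(C)[C@@H](O[Si](C)(C)C(C)(C)C)CC[C@@]1(C)/C=C/CO[Si](C)(C)C(C)(C)C
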